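**Retrosynthetic overview**

1. Target 28 is phenol 6 bound through oxygen to C8 of a 5,6,7-trihydroxy-5,6,7,8-tetrahydrochromone. The trans-5,6-diol is released last from a 5,6-epoxide opened at C5, as in the presumed biosynthesis of these tetrahydrochromones (28 ⇐ 26 ⇐ 25).
2. The C7 oxygen of 25 comes from C5 by a suprafacial [3,3] acetoxy shift (25 ⇐ 24), which carries configuration from C5 to C7.
3. The carbocycle C4a–C5–C6–C7–C8–C8a is the last ring formed, by ring-closing metathesis that makes the C6–C7 bond (24 ⇐ 23). Enabling feature: C6 and C7 are adjacent carbinol carbons (a diol is the retron of an alkene), and their neighbours C5 and C8 sit on C4a and C8a, the two ends of the cis-fixed pyranone double bond, so two 1-oxyallyl arms are held ortho to each other.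
4. 23 ⇐ allyl carbonate 22 + phenol 6 by iridium-catalysed branched-selective allylic etherification (sets the C8–O bond and C8); the C5 carbinol comes from CBS reduction of vinyl ketone 18.
5. Ring order: the chromone of 6 (Claisen condensation, cyclodehydration) and the 4-pyranone of 12 (acylketene–enamine annulation) first, both arms then grown from the ester-activated 2-methyl group and the ester, carbocycle last.

Key step: step 13

Remarks and assumptions: Ar = 7-methoxy-4-oxo-2-(2-phenylethyl)-4H-chromen-6-yl; α = the face of the carbocycle that carries the C8–OAr bond in 28, β = the other face; compound 1 is taken as a catalogue compound; in step 12 the ligand antipode that gives the (S)-ether is used, its facial sense being taken over from aryl-substituted allyl carbonates.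

**Route**

Step 1
Reactants: 1 1-(2,5-dihydroxy-4-methoxyphenyl)ethan-1-one
Product: 2 1-[2-hydroxy-4-methoxy-5-(methoxymethoxy)phenyl]ethan-1-one
Conditions: MOMCl (1.1 equiv), iPr2NEt, CH2Cl2, 0 °C
Reagents that add atoms: chloromethyl methyl ether, COCCl
Why: O-alkylation (MOM protection) should occur only at the C5 phenol, because the C2 phenol is held in a hydrogen bond to the acetyl carbonyl.

Step 2
Reactants: 2 1-[2-hydroxy-4-methoxy-5-(methoxymethoxy)phenyl]ethan-1-one; 3 ethyl 3-phenylpropanoate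
Product: 4 1-[2-hydroxy-4-methoxy-5-(methoxymethoxy)phenyl]-5-phenylpentane-1,3-dione
Conditions: NaH (4 equiv), THF, 65 °C; AcOH quench
Reagents that add atoms: none
Why: Crossed Claisen condensation of the phenoxide–enolate dianion of 2 with the ester, driven by formation of the 1,3-diketone enolate.

Step 3
Reactants: 4 1-[2-hydroxy-4-methoxy-5-(methoxymethoxy)phenyl]-5-phenylpentane-1,3-dione
Product: 6 6-hydroxy-7-methoxy-2-(2-phenylethyl)-4H-chromen-4-one, via MOM-protected chromone 5 (not isolated)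
Conditions: conc. HCl (cat.), MeOH, 65 °C
Reagents that add atoms: none
Why: Acid-catalysed cyclodehydration of the 2-hydroxyaryl 1,3-diketone (classical chromone synthesis) should be followed in the same pot by acetal exchange with methanol, which removes the MOM group.

Step 4
Reactants: 7 2,2,6-trimethyl-4H-1,3-dioxin-4-one; 8 benzyl bromide
Product: 9 2,2-dimethyl-6-(2-phenylethyl)-4H-1,3-dioxin-4-one
Conditions: LiN(iPr)2, THF–DMPU, −78 °C; then 8
Reagents that add atoms: none
Why: γ-Alkylation of the lithium dienolate of the dioxinone (vinylogous enolate alkylation) is established for reactive benzylic halides.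

Step 5
Reactants: 9 2,2-dimethyl-6-(2-phenylethyl)-4H-1,3-dioxin-4-one (2.2 equiv); 10 ethyl (2E)-3-(pyrrolidin-1-yl)but-2-enoate
Product: 12 ethyl 2-methyl-4-oxo-6-(2-phenylethyl)-4H-pyran-3-carboxylate, via acylketene 11 (not isolated)
Conditions: toluene, 110 °C
Reagents that add atoms: none
Why: Thermal retro-[4+2] of the dioxinone releases acylketene 11, which is C-acylated by the enamine β-carbon and cyclises with loss of pyrrolidine (acylketene–enamine annulation to 4-pyranones); the excess of 9 allows for ketene trapped by the released amine.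

Step 6
Reactants: 12 ethyl 2-methyl-4-oxo-6-(2-phenylethyl)-4H-pyran-3-carboxylate; 13 {[tert-butyl(dimethyl)silyl]oxy}acetaldehyde
Product: 15 2-[(1E)-3-{[tert-butyl(dimethyl)silyl]oxy}prop-1-en-1-yl]-4-oxo-6-(2-phenylethyl)-4H-pyran-3-carboxylic acid, via lactone 14 (not isolated)
Conditions: LiN(SiMe3)2 (2.2 equiv), THF, −78 °C; 13; −78 °C to rt; cold 1 M HCl to pH 3
Reagents that add atoms: none
Why: Lateral (vinylogous) deprotonation should occur at the 2-methyl group, whose anion is conjugated to both the ring carbonyl and the ester; aldol addition, lactonisation onto the neighbouring ester and E1cB opening of lactone 14 (the toluate-anion/dihydroisocoumarin sequence) should give the conjugated (E)-alkene.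

Step 7
Reactants: 15 2-[(1E)-3-{[tert-butyl(dimethyl)silyl]oxy}prop-1-en-1-yl]-4-oxo-6-(2-phenylethyl)-4H-pyran-3-carboxylic acid; 16 tributyl(vinyl)stannane
Product: 18 2-[(1E)-3-{[tert-butyl(dimethyl)silyl]oxy}prop-1-en-1-yl]-6-(2-phenylethyl)-3-(prop-2-enoyl)-4H-pyran-4-one, via acid chloride 17 (not isolated)
Conditions: 1-chloro-N,N,2-trimethylprop-1-en-1-amine, CH2Cl2, 0 °C; then 16, Pd2(dba)3 (2.5 mol %), P(2-furyl)3 (10 mol %), THF, 50 °C
Reagents that add atoms: none
Why: Stille acylation (acid chloride plus vinylstannane under zerovalent palladium) forms the vinyl ketone under neutral conditions that should leave the pyranone carbonyl and the silyl ether untouched.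

Step 8
Reactants: 18 2-[(1E)-3-{[tert-butyl(dimethyl)silyl]oxy}prop-1-en-1-yl]-6-(2-phenylethyl)-3-(prop-2-enoyl)-4H-pyran-4-one
Product: 19 2-[(1E)-3-{[tert-butyl(dimethyl)silyl]oxy}prop-1-en-1-yl]-3-[(1R)-1-hydroxyprop-2-en-1-yl]-6-(2-phenylethyl)-4H-pyran-4-one
Conditions: (S)-2-methyl-CBS-oxazaborolidine (0.3 equiv), catecholborane (1.5 equiv), toluene, −78 °C; MeOH quench
Reagents that add atoms: none
Why: Corey–Bakshi–Shibata reduction; the fully substituted pyranonyl group acts as the large and the vinyl group as the small substituent, so the (S)-catalyst should deliver hydride to give the (R)-carbinol, and catecholborane at low temperature reduces 1,2 and not 1,4.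

Step 9
Reactants: 19 2-[(1E)-3-{[tert-butyl(dimethyl)silyl]oxy}prop-1-en-1-yl]-3-[(1R)-1-hydroxyprop-2-en-1-yl]-6-(2-phenylethyl)-4H-pyran-4-one
Product: 20 (1R)-1-{2-[(1E)-3-{[tert-butyl(dimethyl)silyl]oxy}prop-1-en-1-yl]-4-oxo-6-(2-phenylethyl)-4H-pyran-3-yl}prop-2-en-1-yl acetate
Conditions: Ac2O, pyridine, DMAP (cat.), CH2Cl2, 0 °C
Reagents that add atoms: acetic anhydride, CC(=O)OC(C)=O
Why: DMAP-catalysed acylation without change at the stereocentre; the acetate blocks intramolecular etherification in step 12 and is the migrating group of step 14.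

Step 10
Reactants: 20 (1R)-1-{2-[(1E)-3-{[tert-butyl(dimethyl)silyl]oxy}prop-1-en-1-yl]-4-oxo-6-(2-phenylethyl)-4H-pyran-3-yl}prop-2-en-1-yl acetate
Product: 21 (1R)-1-{2-[(1E)-3-hydroxyprop-1-en-1-yl]-4-oxo-6-(2-phenylethyl)-4H-pyran-3-yl}prop-2-en-1-yl acetate
Conditions: HF·pyridine, THF–pyridine, 0 °C
Reagents that add atoms: none
Why: Fluoride-mediated desilylation of the primary silyl ether under buffered conditions should leave the allylic acetate in place.

Step 11
Reactants: 21 (1R)-1-{2-[(1E)-3-hydroxyprop-1-en-1-yl]-4-oxo-6-(2-phenylethyl)-4H-pyran-3-yl}prop-2-en-1-yl acetate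
Product: 22 (1R)-1-{2-[(1E)-3-(methoxycarbonyloxy)prop-1-en-1-yl]-4-oxo-6-(2-phenylethyl)-4H-pyran-3-yl}prop-2-en-1-yl acetate
Conditions: ClCO2Me, pyridine, CH2Cl2, 0 °C
Reagents that add atoms: methyl chloroformate, COC(=O)Cl
Why: Acylation of the primary allylic alcohol gives the carbonate leaving group needed for the allyliridium chemistry of step 12.

Step 12
Reactants: 22 (1R)-1-{2-[(1E)-3-(methoxycarbonyloxy)prop-1-en-1-yl]-4-oxo-6-(2-phenylethyl)-4H-pyran-3-yl}prop-2-en-1-yl acetate; 6 6-hydroxy-7-methoxy-2-(2-phenylethyl)-4H-chromen-4-one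
Product: 23 (1R)-1-{2-[(1S)-1-(ArO)prop-2-en-1-yl]-4-oxo-6-(2-phenylethyl)-4H-pyran-3-yl}prop-2-en-1-yl acetate
Conditions: [Ir(cod)Cl]2 (2 mol %), O,O'-(1,1'-binaphthalene-2,2'-diyl) N,N-bis(1-phenylethyl)phosphoramidite (4 mol %, antipode as stated above), 1,5,7-triazabicyclo[4.4.0]dec-5-ene (8 mol %), THF, rt
Reagents that add atoms: none
Why: Iridium-catalysed enantioselective allylic etherification; the cyclometalated iridium–phosphoramidite catalyst should ionise the primary carbonate much faster than the secondary acetate, the phenoxide attacks the substituted allyl terminus to give the branched ether, and the configuration at C8 is set by the ligand.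

Step 13
Reactants: 23 (1R)-1-{2-[(1S)-1-(ArO)prop-2-en-1-yl]-4-oxo-6-(2-phenylethyl)-4H-pyran-3-yl}prop-2-en-1-yl acetate
Product: 24 (5R,8S)-8-(ArO)-4-oxo-2-(2-phenylethyl)-5,8-dihydro-4H-chromen-5-yl acetate
Conditions: second-generation Hoveyda–Grubbs catalyst [(H2IMes)Cl2Ru=CH(2-iPrO-C6H4), 5 mol %], 1,4-benzoquinone (10 mol %), CH2Cl2 (5 mM), 40 °C
Reagents that add atoms: none
Why: Ring-closing olefin metathesis: the ruthenium alkylidene loads onto one vinyl group, undergoes intramolecular [2+2] cycloaddition with the other to a ruthenacyclobutane, and cycloreversion releases ethene and the C6=C7 bond. The closest known reaction type is the ring-closing metathesis of arenes bearing two ortho 1-oxyallyl groups to 1,4-dihydronaphthalene-1,4-diol derivatives. One ring is closed, the six-membered carbocycle C4a–C5–C6–C7–C8–C8a, by metathesis between the terminal alkene carbons of two side chains held on adjacent carbons of the pyranone. No new stereocentre is formed; C5 (R, from step 8) and C8 (S, from step 12) are not touched and end up cis on the new ring. The step needs cyclisation to win over oligomerisation and needs the absence of ruthenium-hydride double-bond migration, which would lead on to aromatisation by loss of acetic acid or of the phenol; the first is secured by the cis-fixed C4a=C8a double bond that holds the two allylic carbons 1,2 on a planar unit and by high dilution, the second by the benzoquinone additive and the mild temperature.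

Step 14
Reactants: 24 (5R,8S)-8-(ArO)-4-oxo-2-(2-phenylethyl)-5,8-dihydro-4H-chromen-5-yl acetate
Product: 25 (7S,8S)-8-(ArO)-4-oxo-2-(2-phenylethyl)-7,8-dihydro-4H-chromen-7-yl acetate
Conditions: PdCl2(MeCN)2 (10 mol %), THF, 23 °C
Reagents that add atoms: none
Why: Divalent-palladium-catalysed [3,3]-sigmatropic (cyclisation-induced) rearrangement of the allylic acetate; the acetate carbonyl oxygen adds to C7 on the face that carries the C5–O bond before that bond breaks, so the shift is suprafacial and should move the α oxygen from C5 to C7 (cis to the C8 aryloxy group), driven by conjugation of the new C5=C6 bond with the pyranone.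

Step 15
Reactants: 25 (7S,8S)-8-(ArO)-4-oxo-2-(2-phenylethyl)-7,8-dihydro-4H-chromen-7-yl acetate
Product: 26 (5R,6R,7S,8S)-8-(ArO)-5,6-epoxy-4-oxo-2-(2-phenylethyl)-5,6,7,8-tetrahydro-4H-chromen-7-yl acetate
Conditions: dimethyldioxirane (1.2 equiv, acetone solution), CH2Cl2, 0 °C
Reagents that add atoms: dimethyldioxirane, CC1(C)OO1
Why: Neutral dioxirane epoxidation should take place at the C5=C6 bond, which is more electron-rich than the vinylogous-ester double bonds, and from the β face, opposite to the cis C7 acetoxy and C8 aryloxy groups.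

Step 16
Reactants: 26 (5R,6R,7S,8S)-8-(ArO)-5,6-epoxy-4-oxo-2-(2-phenylethyl)-5,6,7,8-tetrahydro-4H-chromen-7-yl acetate
Product: 28 (5S,6R,7S,8S)-5,6,7-trihydroxy-8-(ArO)-2-(2-phenylethyl)-5,6,7,8-tetrahydro-4H-chromen-4-one, via diol monoacetate 27 (not isolated)
Conditions: THF–H2O (3:1), HClO4 (5 mol %), 0 °C; extraction; then K2CO3 (0.3 equiv), MeOH, 0 °C
Reagents that add atoms: water, O
Why: Acid-catalysed epoxide hydrolysis should open the epoxide at C5, where developing positive charge is stabilised through C4a=C8a by the ring oxygen, with inversion to give the 5α,6β-diol (participation of the C7 acetate across to C5 would deliver the same α oxygen), and mild transesterification then removes the acetyl group.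

**Compound list**

1 | 1-(2,5-dihydroxy-4-methoxyphenyl)ethan-1-one | CC(=O)c1cc(O)c(OC)cc1O | starting material
2 | 1-[2-hydroxy-4-methoxy-5-(methoxymethoxy)phenyl]ethan-1-one | CC(=O)c1cc(OCOC)c(OC)cc1O | intermediate
3 | ethyl 3-phenylpropanoate | CCOC(=O)CCc1ccccc1 | starting material
4 | 1-[2-hydroxy-4-methoxy-5-(methoxymethoxy)phenyl]-5-phenylpentane-1,3-dione | O=C(CC(=O)CCc1ccccc1)c1cc(OCOC)c(OC)cc1O | intermediate
5 | 7-methoxy-6-(methoxymethoxy)-2-(2-phenylethyl)-4H-chromen-4-one | COc1cc2oc(CCc3ccccc3)cc(=O)c2cc1OCOC | intermediate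
6 | 6-hydroxy-7-methoxy-2-(2-phenylethyl)-4H-chromen-4-one | COc1cc2oc(CCc3ccccc3)cc(=O)c2cc1O | intermediate
7 | 2,2,6-trimethyl-4H-1,3-dioxin-4-one | CC1=CC(=O)OC(C)(C)O1 | starting material
8 | benzyl bromide | BrCc1ccccc1 | starting material
9 | 2,2-dimethyl-6-(2-phenylethyl)-4H-1,3-dioxin-4-one | CC1(C)OC(=O)C=C(CCc2ccccc2)O1 | intermediate
10 | ethyl (2E)-3-(pyrrolidin-1-yl)but-2-enoate | CCOC(=O)/C=C(\C)N1CCCC1 | starting material
11 | 3-oxo-5-phenylpent-1-en-1-one (acylketene) | O=C=CC(=O)CCc1ccccc1 | intermediate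
12 | ethyl 2-methyl-4-oxo-6-(2-phenylethyl)-4H-pyran-3-carboxylate | CCOC(=O)c1c(C)oc(CCc2ccccc2)cc1=O | intermediate
13 | {[tert-butyl(dimethyl)silyl]oxy}acetaldehyde | O=CCO[Si](C)(C)C(C)(C)C | starting material
14 | 7-({[tert-butyl(dimethyl)silyl]oxy}methyl)-2-(2-phenylethyl)-7,8-dihydro-4H,5H-pyrano[4,3-b]pyran-4,5-dione (racemic) | O=C1OC(CO[Si](C)(C)C(C)(C)C)Cc2oc(CCc3ccccc3)cc(=O)c21 | intermediate
15 | 2-[(1E)-3-{[tert-butyl(dimethyl)silyl]oxy}prop-1-en-1-yl]-4-oxo-6-(2-phenylethyl)-4H-pyran-3-carboxylic acid | OC(=O)c1c(/C=C/CO[Si](C)(C)C(C)(C)C)oc(CCc2ccccc2)cc1=O | intermediate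
16 | tributyl(vinyl)stannane | C=C[Sn](CCCC)(CCCC)CCCC | starting material
17 | 2-[(1E)-3-{[tert-butyl(dimethyl)silyl]oxy}prop-1-en-1-yl]-4-oxo-6-(2-phenylethyl)-4H-pyran-3-carbonyl chloride | ClC(=O)c1c(/C=C/CO[Si](C)(C)C(C)(C)C)oc(CCc2ccccc2)cc1=O | intermediate
18 | 2-[(1E)-3-{[tert-butyl(dimethyl)silyl]oxy}prop-1-en-1-yl]-6-(2-phenylethyl)-3-(prop-2-enoyl)-4H-pyran-4-one | C=CC(=O)c1c(/C=C/CO[Si](C)(C)C(C)(C)C)oc(CCc2ccccc2)cc1=O | intermediate
19 | 2-[(1E)-3-{[tert-butyl(dimethyl)silyl]oxy}prop-1-en-1-yl]-3-[(1R)-1-hydroxyprop-2-en-1-yl]-6-(2-phenylethyl)-4H-pyran-4-one | C=C[C@@H](O)c1c(/C=C/CO[Si](C)(C)C(C)(C)C)oc(CCc2ccccc2)cc1=O | intermediate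
20 | (1R)-1-{2-[(1E)-3-{[tert-butyl(dimethyl)silyl]oxy}prop-1-en-1-yl]-4-oxo-6-(2-phenylethyl)-4H-pyran-3-yl}prop-2-en-1-yl acetate | C=C[C@@H](OC(C)=O)c1c(/C=C/CO[Si](C)(C)C(C)(C)C)oc(CCc2ccccc2)cc1=O | intermediate
21 | (1R)-1-{2-[(1E)-3-hydroxyprop-1-en-1-yl]-4-oxo-6-(2-phenylethyl)-4H-pyran-3-yl}prop-2-en-1-yl acetate | C=C[C@@H](OC(C)=O)c1c(/C=C/CO)oc(CCc2ccccc2)cc1=O | intermediate
22 | (1R)-1-{2-[(1E)-3-(methoxycarbonyloxy)prop-1-en-1-yl]-4-oxo-6-(2-phenylethyl)-4H-pyran-3-yl}prop-2-en-1-yl acetate | C=C[C@@H](OC(C)=O)c1c(/C=C/COC(=O)OC)oc(CCc2ccccc2)cc1=O | intermediate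
23 | (1R)-1-{2-[(1S)-1-(ArO)prop-2-en-1-yl]-4-oxo-6-(2-phenylethyl)-4H-pyran-3-yl}prop-2-en-1-yl acetate | COc1cc2oc(CCc3ccccc3)cc(=O)c2cc1O[C@@H](C=C)c1oc(CCc2ccccc2)cc(=O)c1[C@H](OC(C)=O)C=C | intermediate
24 | (5R,8S)-8-(ArO)-4-oxo-2-(2-phenylethyl)-5,8-dihydro-4H-chromen-5-yl acetate (5-OAc and 8-OAr cis) | COc1cc2oc(CCc3ccccc3)cc(=O)c2cc1O[C@@H]1c2oc(CCc3ccccc3)cc(=O)c2[C@H](OC(C)=O)C=C1 | intermediate
25 | (7S,8S)-8-(ArO)-4-oxo-2-(2-phenylethyl)-7,8-dihydro-4H-chromen-7-yl acetate (7-OAc and 8-OAr cis) | COc1cc2oc(CCc3ccccc3)cc(=O)c2cc1O[C@@H]1c2oc(CCc3ccccc3)cc(=O)c2C=C[C@@H]1OC(C)=O | intermediate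
26 | (5R,6R,7S,8S)-8-(ArO)-5,6-epoxy-4-oxo-2-(2-phenylethyl)-5,6,7,8-tetrahydro-4H-chromen-7-yl acetate (epoxide trans to 7-OAc and 8-OAr) | COc1cc2oc(CCc3ccccc3)cc(=O)c2cc1O[C@@H]1c2oc(CCc3ccccc3)cc(=O)c2[C@H]2O[C@H]2[C@@H]1OC(C)=O | intermediate
27 | (5S,6R,7S,8S)-8-(ArO)-5,6-dihydroxy-4-oxo-2-(2-phenylethyl)-5,6,7,8-tetrahydro-4H-chromen-7-yl acetate | COc1cc2oc(CCc3ccccc3)cc(=O)c2cc1O[C@@H]1c2oc(CCc3ccccc3)cc(=O)c2[C@H](O)[C@@H](O)[C@@H]1OC(C)=O | intermediate
28 | (5S,6R,7S,8S)-5,6,7-trihydroxy-8-(ArO)-2-(2-phenylethyl)-5,6,7,8-tetrahydro-4H-chromen-4-one | COc1cc2oc(CCc3ccccc3)cc(=O)c2cc1O[C@@H]1c2oc(CCc3ccccc3)cc(=O)c2[C@H](O)[C@@H](O)[C@@H]1O | target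

**Summary**

Total step count: 16. Longest linear sequence: 13 steps (7 to 28, steps 4 to 16).

Steps most likely to fail:

Step 14. The cyclic acetate may not enter the cyclisation-induced pathway, or ionisation at C5 may come first and be followed by loss of acetic acid or of the phenol with aromatisation of the carbocycle. The fallback sets out from 24 and comes back at 25. Methanolysis of the acetate (K2CO3, MeOH, 0 °C) should give the (5R,8S)-allylic alcohol F1. Hydroxyl-directed epoxidation (VO(acac)2, tBuOOH, CH2Cl2) should give the all-cis epoxy alcohol F2. Oxidation with Dess–Martin periodinane should give the epoxy ketone F3. Wharton transposition (N2H4·H2O, AcOH, MeOH) should give the (7S,8S)-allylic alcohol F4, in which the former epoxide oxygen stays on C7 on the α face. Acetylation (Ac2O, pyridine) then gives 25.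

Step 12. The phenoxide may attack the unsubstituted allyl terminus, base may move the terminal double bond into conjugation with the pyranone, or the secondary allylic acetate may be ionised in competition. The fallback sets out from 21 and comes back at 23. Sharpless asymmetric epoxidation (Ti(OiPr)4, L-(+)-diethyl tartrate, tBuOOH, 4 Å sieves, −20 °C) should give the (2S,3R)-epoxy alcohol F5. Opening at C3 with phenol 6, mediated by Ti(OiPr)4 and with inversion, should give the aryloxy diol F6. 1,1'-Thiocarbonyldiimidazole should convert it into the cyclic thiocarbonate F7. Corey–Winter olefination with 1,3-dimethyl-2-phenyl-1,3,2-diazaphospholidine at 40 °C then gives 23.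

Step 16. Water may attack on the β face after full ionisation at C5 (cis diol), the C7 acetate may attack C6, or the epoxide may collapse to an aromatic chromone. The fallback sets out from 25 and comes back at 28. Dihydroxylation (OsO4 cat., N-methylmorpholine N-oxide, acetone–water) from the β face should give the cis-5,6-diol F8. Mitsunobu inversion of the activated C5 hydroxyl with 4-nitrobenzoic acid (PPh3, diisopropyl azodicarboxylate) should give the 5α-(4-nitrobenzoate) F9. Methanolysis of both esters (K2CO3, MeOH, 0 °C) then gives 28.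

Further compounds
F1 | step 14 | (5R,8S)-8-(ArO)-5-hydroxy-2-(2-phenylethyl)-5,8-dihydro-4H-chromen-4-one | COc1cc2oc(CCc3ccccc3)cc(=O)c2cc1O[C@@H]1c2oc(CCc3ccccc3)cc(=O)c2[C@H](O)C=C1
F2 | step 14 | 8-(ArO)-6,7-epoxy-5-hydroxy-2-(2-phenylethyl)-5,6,7,8-tetrahydro-4H-chromen-4-one with hydroxyl, epoxide and aryloxy group all on the α face | COc1cc2oc(CCc3ccccc3)cc(=O)c2cc1O[C@@H]1c2oc(CCc3ccccc3)cc(=O)c2[C@H](O)[C@@H]2O[C@H]12
F3 | step 14 | 8-(ArO)-6,7-epoxy-2-(2-phenylethyl)-7,8-dihydro-4H-chromene-4,5(6H)-dione with epoxide and aryloxy group on the α face | COc1cc2oc(CCc3ccccc3)cc(=O)c2cc1O[C@@H]1c2oc(CCc3ccccc3)cc(=O)c2C(=O)[C@@H]2O[C@H]12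
F4 | step 14 | (7S,8S)-8-(ArO)-7-hydroxy-2-(2-phenylethyl)-7,8-dihydro-4H-chromen-4-one | COc1cc2oc(CCc3ccccc3)cc(=O)c2cc1O[C@@H]1c2oc(CCc3ccccc3)cc(=O)c2C=C[C@@H]1O
F5 | step 12 | (1R)-1-{2-[(2R,3S)-3-(hydroxymethyl)oxiran-2-yl]-4-oxo-6-(2-phenylethyl)-4H-pyran-3-yl}prop-2-en-1-yl acetate (the (2S,3R)-epoxy alcohol in epoxy-alcohol numbering) | OC[C@@H]1O[C@H]1c1oc(CCc2ccccc2)cc(=O)c1[C@H](OC(C)=O)C=C
F6 | step 12 | (1R)-1-{2-[(1S,2S)-1-(ArO)-2,3-dihydroxypropyl]-4-oxo-6-(2-phenylethyl)-4H-pyran-3-yl}prop-2-en-1-yl acetate | COc1cc2oc(CCc3ccccc3)cc(=O)c2cc1O[C@@H]([C@@H](O)CO)c1oc(CCc2ccccc2)cc(=O)c1[C@H](OC(C)=O)C=C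
F7 | step 12 | cyclic thiocarbonate (2-thioxo-1,3-dioxolane) of the diol F6 | COc1cc2oc(CCc3ccccc3)cc(=O)c2cc1O[C@@H]([C@@H]1COC(=S)O1)c1oc(CCc2ccccc2)cc(=O)c1[C@H](OC(C)=O)C=C
F8 | step 16 | 8-(ArO)-5,6-dihydroxy-4-oxo-2-(2-phenylethyl)-5,6,7,8-tetrahydro-4H-chromen-7-yl acetate with both hydroxyls on the β face | COc1cc2oc(CCc3ccccc3)cc(=O)c2cc1O[C@@H]1c2oc(CCc3ccccc3)cc(=O)c2[C@@H](O)[C@@H](O)[C@@H]1OC(C)=O
F9 | step 16 | 7-acetoxy-8-(ArO)-6-hydroxy-4-oxo-2-(2-phenylethyl)-5,6,7,8-tetrahydro-4H-chromen-5-yl 4-nitrobenzoate with the 5-ester on the α face and the 6-hydroxyl on the β face | COc1cc2oc(CCc3ccccc3)cc(=O)c2cc1O[C@@H]1c2oc(CCc3ccccc3)cc(=O)c2[C@H](OC(=O)c3ccc(cc3)[N+](=O)[O-])[C@@H](O)[C@@H]1OC(C)=O
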